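**Plan**
Locants follow the hydroazulene numbering of the target: C3 = C(OH)(iPr), C3a = ring-fusion CH, C4 = CH–O, C8a = quaternary C–CH3.
Cuts, in retrosynthetic order: the ester C–O at C4; the C3–C3a bond of the cyclopentane; the C8a–C1 bond; the cycloheptadienone back to 2,5-dimethylfuran and a three-carbon oxyallyl unit.
Enabling feature: O–C3 is β to the C4 carbonyl (an aldol pattern) and C3–H is 1,5 to C3a through the quaternary C8a, which has no hydrogen. A carbenoid at C3a of the cycloheptenone can therefore insert into the C3–H bond of a secondary silyl ether.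
Forward order: the seven-membered ring is made first ((4+3) cycloaddition, hydrogenation, ring opening to the symmetric dienone). The C1–C2–C3 chain is then joined at C8a by asymmetric conjugate addition, and the cyclopentane is closed last by C–H insertion.
Stereochemistry: C3 from a Sharpless kinetic resolution, carried into the tertiary carbinol with retention; C8a from ligand control; C3a by equilibration to the trans-fused ketone; C4 by hydroxyl-directed hydride delivery.

Key step: step 8

Remark: the phosphoramidite antipode used in step 6 is assumed to be the one that gives the 6S ketone; the sense of induction would have to be confirmed.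

Step 1
Reactants: 1 2,5-dimethylfuran; 2 1,1,3,3-tetrabromopropan-2-one
Product: 4 (1R,5S)-1,5-dimethyl-8-oxabicyclo[3.2.1]oct-6-en-3-one (meso), via dibromo cycloadduct 3 (not isolated)
Conditions: Zn, B(OEt)3, THF, 0 °C to rt; then Zn/Cu couple, NH4Cl, MeOH, rt
Reagents that add atoms: none
Why: Zinc reduces 2 to a dibromo-oxyallyl cation that adds across the furan diene in a (4+3) cycloaddition, and Zn/Cu then removes both bromines; the bridged product is meso, its bridgehead centers being fixed by the ring.

Step 2
Reactants: 4 (1R,5S)-1,5-dimethyl-8-oxabicyclo[3.2.1]oct-6-en-3-one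
Product: 5 (1R,5S)-1,5-dimethyl-8-oxabicyclo[3.2.1]octan-3-one (meso)
Conditions: H2 (1 atm), Pd/C, EtOAc, rt
Reagents that add atoms: none
Why: Catalytic hydrogenation of the strained bridge alkene should leave ketone and ether untouched; no new stereocenter arises.

Step 3
Reactants: 5 (1R,5S)-1,5-dimethyl-8-oxabicyclo[3.2.1]octan-3-one
Product: 7 3,6-dimethylcyclohepta-2,6-dien-1-one, via hydroxy enone 6 (not isolated)
Conditions: TsOH·H2O (10 mol%), toluene, reflux, Dean–Stark
Reagents that add atoms: none
Why: Acid-catalysed β-elimination of the bridging tertiary ether (retro-oxa-Michael ring opening) and dehydration of the resulting tertiary β-hydroxy ketone should place both double bonds in conjugation with the carbonyl, giving the achiral cross-conjugated dienone.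

Step 4
Reactants: 8 racemic 4-methylpent-1-en-3-ol
Product: 9 (S)-4-methylpent-1-en-3-ol
Conditions: Ti(OiPr)4 (10 mol%), D-(−)-DIPT (15 mol%), t-BuOOH (0.6 equiv), 4 Å MS, CH2Cl2, −20 °C
Reagents that add atoms: none
Why: Sharpless kinetic resolution: with D-(−)-DIPT the R alcohol should be epoxidised much faster, so the S alcohol (the future C3 center) is recovered.

Step 5
Reactants: 9 (S)-4-methylpent-1-en-3-ol
Product: 10 (S)-triethyl[(4-methylpent-1-en-3-yl)oxy]silane
Conditions: TESCl, imidazole, CH2Cl2, 0 °C to rt
Reagents that add atoms: chlorotriethylsilane CC[Si](Cl)(CC)CC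
Why: Standard silylation; the silyl ether activates the adjacent C–H bond for the later insertion and prevents O–H insertion.

Step 6
Reactants: 10 (S)-triethyl[(4-methylpent-1-en-3-yl)oxy]silane; 7 3,6-dimethylcyclohepta-2,6-dien-1-one
Product: 13 (6S)-3,6-dimethyl-6-[(3R)-4-methyl-3-(triethylsilyloxy)pentyl]cyclohept-2-en-1-one, via alkylzirconocene chloride 11 (not isolated), via silyl dienol ether 12 (not isolated)
Conditions: Cp2Zr(H)Cl, CH2Cl2, rt; then 7, CuCl (10 mol%), BINOL-derived phosphoramidite (10 mol%), AgNTf2 (15 mol%), TMSCl, Et2O, rt; aq. NH4Cl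
Reagents that add atoms: none
Why: Hydrozirconation of the terminal alkene and copper-catalysed asymmetric conjugate addition of the alkylzirconocene to one of the two homotopic β-methyl enone units creates the quaternary center, whose 6S configuration is set by the ligand because the carbinol center is remote; the adduct is held as a silyl dienol ether, so a second addition cannot follow.

Step 7
Reactants: 13 (6S)-3,6-dimethyl-6-[(3R)-4-methyl-3-(triethylsilyloxy)pentyl]cyclohept-2-en-1-one
Product: 15 (6S)-7-diazo-3,6-dimethyl-6-[(3R)-4-methyl-3-(triethylsilyloxy)pentyl]cyclohept-2-en-1-one, via trifluoroacetyl ketone 14 (not isolated)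
Conditions: LiN(SiMe3)2, THF, −78 °C; CF3CO2CH2CF3; then MsN3, Et3N, H2O, MeCN, rt
Reagents that add atoms: methanesulfonyl azide CS(=O)(=O)N=[N+]=[N-]
Why: Detrifluoroacetylative Regitz diazo transfer at the only sp3 α-carbon of the enone; no stereocenter is touched.

Step 8
Reactants: 15 (6S)-7-diazo-3,6-dimethyl-6-[(3R)-4-methyl-3-(triethylsilyloxy)pentyl]cyclohept-2-en-1-one
Product: 17 (3R,3aR,8aS)-3-isopropyl-6,8a-dimethyl-3-(triethylsilyloxy)-2,3,3a,7,8,8a-hexahydroazulen-4(1H)-one (trans-fused), via cis-fused epimer 16 (not isolated)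
Conditions: Rh2(OAc)4 (1 mol%), CH2Cl2, 40 °C; then DBU (0.3 equiv), rt
Reagents that add atoms: none
Why: Rh2(OAc)4 converts the diazo ketone into an electrophilic rhodium carbenoid at the future C3a, which inserts in a concerted three-centre transition state into the tertiary C3–H bond five atoms away; this is the intramolecular 1,5 C–H insertion of α-diazo ketones, and insertion next to a silyloxy group is the C–H counterpart of an aldol addition. The cyclopentane closes by joining the carbenoid carbon of the seven-membered ring to the fifth atom of its side chain (1,5-insertion, the new ring fused at C3a–C8a). C3: the insertion goes with retention, so the carbinol center set in step 4 becomes the 3R tertiary carbinol with oxygen cis to the angular methyl group, whatever the facial course of the closure. C3a: the chain must reach the vacant carbenoid orbital from the face of C8a that carries it, which should give the cis-fused epimer 16 first; C3a is then the enolisable α-carbon of the ketone, and DBU in the same flask should move it to the trans-fused 17, in which the isopropyl group lies beside H-3a instead of beside C4 and which is also the product of protonation anti to the angular methyl group. The step needs site selectivity for one C–H bond: this bond is the only one in a 1,5-relationship on a flexible tether, it is tertiary and activated by oxygen, the bulky silyl ether disfavours attack of the carbenoid on oxygen, and the quaternary C8a offers no hydrogen for a 1,2-shift.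

Step 9
Reactants: 17 (3R,3aR,8aS)-3-isopropyl-6,8a-dimethyl-3-(triethylsilyloxy)-2,3,3a,7,8,8a-hexahydroazulen-4(1H)-one
Product: 18 (3R,3aR,8aS)-3-hydroxy-3-isopropyl-6,8a-dimethyl-2,3,3a,7,8,8a-hexahydroazulen-4(1H)-one
Conditions: HF·pyridine, THF/pyridine, 0 °C to rt
Reagents that add atoms: none
Why: Fluoride-mediated cleavage of the tertiary silyl ether under non-basic conditions should avoid retro-aldol opening and epimerisation of the β-hydroxy ketone.

Step 10
Reactants: 18 (3R,3aR,8aS)-3-hydroxy-3-isopropyl-6,8a-dimethyl-2,3,3a,7,8,8a-hexahydroazulen-4(1H)-one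
Product: 19 (3R,3aS,4S,8aS)-3-isopropyl-6,8a-dimethyl-1,2,3,3a,4,7,8,8a-octahydroazulene-3,4-diol
Conditions: Me4NBH(OAc)3, MeCN/AcOH, −30 °C
Reagents that add atoms: none
Why: Evans–Saksena reduction: the tertiary hydroxyl binds boron and should deliver hydride intramolecularly to the face of the enone carbonyl on which it sits, giving the 1,3-anti diol (4S) by 1,2-reduction only.

Step 11
Reactants: 19 (3R,3aS,4S,8aS)-3-isopropyl-6,8a-dimethyl-1,2,3,3a,4,7,8,8a-octahydroazulene-3,4-diol; 20 4-methoxybenzoyl chloride
Product: 21 (3R,3aS,4S,8aS)-3-hydroxy-3-isopropyl-6,8a-dimethyl-1,2,3,3a,4,7,8,8a-octahydroazulen-4-yl 4-methoxybenzoate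
Conditions: pyridine, DMAP (cat.), CH2Cl2, 0 °C to rt
Reagents that add atoms: none
Why: DMAP-catalysed acylation should discriminate the secondary allylic hydroxyl from the hindered tertiary one; no stereocenter is affected.

**Compound list**
1 | 2,5-dimethylfuran | Cc1ccc(C)o1 | starting material
2 | 1,1,3,3-tetrabromopropan-2-one | BrC(Br)C(=O)C(Br)Br | starting material
3 | 2,4-dibromo-1,5-dimethyl-8-oxabicyclo[3.2.1]oct-6-en-3-one (formed in the flask; mixture of bromine epimers) | C[C@]12C(Br)C(=O)C(Br)[C@](C)(O1)C=C2 | intermediate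
4 | (1R,5S)-1,5-dimethyl-8-oxabicyclo[3.2.1]oct-6-en-3-one (meso) | C[C@]12CC(=O)C[C@](C)(O1)C=C2 | intermediate
5 | (1R,5S)-1,5-dimethyl-8-oxabicyclo[3.2.1]octan-3-one (meso) | C[C@]12CC(=O)C[C@](C)(O1)CC2 | intermediate
6 | 6-hydroxy-3,6-dimethylcyclohept-2-en-1-one (formed in the flask; racemic) | CC1=CC(=O)CC(C)(O)CC1 | intermediate
7 | 3,6-dimethylcyclohepta-2,6-dien-1-one | CC1=CC(=O)C=C(C)CC1 | intermediate
8 | racemic 4-methylpent-1-en-3-ol | C=CC(O)C(C)C | starting material
9 | (S)-4-methylpent-1-en-3-ol | C=C[C@@H](O)C(C)C | intermediate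
10 | (S)-triethyl[(4-methylpent-1-en-3-yl)oxy]silane | C=C[C@@H](O[Si](CC)(CC)CC)C(C)C | intermediate
11 | chlorobis(cyclopentadienyl)[(3R)-4-methyl-3-(triethylsilyloxy)pentyl]zirconium (formed in the flask) | Cl[Zr](C1C=CC=C1)(C1C=CC=C1)CC[C@@H](O[Si](CC)(CC)CC)C(C)C | intermediate
12 | trimethyl{[(7S)-4,7-dimethyl-7-[(3R)-4-methyl-3-(triethylsilyloxy)pentyl]cyclohepta-1,3-dien-2-yl]oxy}silane (formed in the flask) | C[Si](C)(C)OC1=C[C@](C)(CC[C@@H](O[Si](CC)(CC)CC)C(C)C)CCC(C)=C1 | intermediate
13 | (6S)-3,6-dimethyl-6-[(3R)-4-methyl-3-(triethylsilyloxy)pentyl]cyclohept-2-en-1-one | O=C1C=C(C)CC[C@@](C)(CC[C@@H](O[Si](CC)(CC)CC)C(C)C)C1 | intermediate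
14 | (6S)-3,6-dimethyl-6-[(3R)-4-methyl-3-(triethylsilyloxy)pentyl]-7-(trifluoroacetyl)cyclohept-2-en-1-one (formed in the flask; C7 epimers and enol) | O=C1C=C(C)CC[C@@](C)(CC[C@@H](O[Si](CC)(CC)CC)C(C)C)C1C(=O)C(F)(F)F | intermediate
15 | (6S)-7-diazo-3,6-dimethyl-6-[(3R)-4-methyl-3-(triethylsilyloxy)pentyl]cyclohept-2-en-1-one | O=C1C=C(C)CC[C@@](C)(CC[C@@H](O[Si](CC)(CC)CC)C(C)C)C1=[N+]=[N-] | intermediate
16 | (3R,3aS,8aS)-3-isopropyl-6,8a-dimethyl-3-(triethylsilyloxy)-2,3,3a,7,8,8a-hexahydroazulen-4(1H)-one (cis-fused; formed in the flask) | O=C1C=C(C)CC[C@@]2(C)CC[C@@](O[Si](CC)(CC)CC)(C(C)C)[C@@H]12 | intermediate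
17 | (3R,3aR,8aS)-3-isopropyl-6,8a-dimethyl-3-(triethylsilyloxy)-2,3,3a,7,8,8a-hexahydroazulen-4(1H)-one (trans-fused) | O=C1C=C(C)CC[C@@]2(C)CC[C@@](O[Si](CC)(CC)CC)(C(C)C)[C@H]12 | intermediate
18 | (3R,3aR,8aS)-3-hydroxy-3-isopropyl-6,8a-dimethyl-2,3,3a,7,8,8a-hexahydroazulen-4(1H)-one | O=C1C=C(C)CC[C@@]2(C)CC[C@@](O)(C(C)C)[C@H]12 | intermediate
19 | (3R,3aS,4S,8aS)-3-isopropyl-6,8a-dimethyl-1,2,3,3a,4,7,8,8a-octahydroazulene-3,4-diol | O[C@H]1C=C(C)CC[C@@]2(C)CC[C@@](O)(C(C)C)[C@H]12 | intermediate
20 | 4-methoxybenzoyl chloride | COc1ccc(cc1)C(Cl)=O | starting material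
21 | (3R,3aS,4S,8aS)-3-hydroxy-3-isopropyl-6,8a-dimethyl-1,2,3,3a,4,7,8,8a-octahydroazulen-4-yl 4-methoxybenzoate | COc1ccc(C(=O)O[C@H]2C=C(C)CC[C@@]3(C)CC[C@@](O)(C(C)C)[C@H]23)cc1 | target

**Count**
Total: 11 steps. Longest linear sequence: 9 steps (steps 1–3 and 6–11); steps 4 and 5 form a two-step side branch that joins at step 6.

**Steps most likely to fail**

1. Step 8. The C–H bond to be attacked lies between a silyloxy and an isopropyl group, so the carbenoid may be diverted into attack on the ether oxygen followed by a 1,2-shift, migration of a C8a substituent, or dimerisation. The epimerisation may also stall, or be overtaken by β-elimination of silanolate from the enolate. Fallback, setting out from 13: HF·pyridine would give the hydroxy ketone F1 and Dess–Martin periodinane the diketone F2. KOt-Bu in t-BuOH/THF at 0 °C would then close the cyclopentane by a reversible intramolecular aldol addition. Under equilibration this should settle on 18, the isomer with OH hydrogen-bonded to the carbonyl and the isopropyl group beside H-3a. The route is rejoined at 18.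

2. Step 6. Transmetalation of the γ-branched alkylzirconocene may be slow, or facial selectivity on the dienone may be poor. Fallback, setting out from 10: hydrozirconation with Cp2Zr(H)Cl and iodinolysis with I2 would give the iodide F3, and Mg in THF the Grignard reagent F4. Its addition to 7 mediated by CuBr·SMe2 and BF3·OEt2 (THF, −78 °C) would give 13 together with its 6R epimer F5. The two are diastereomers because of the carbinol center, and F5 would be removed by chromatography. The route is rejoined at 13.

3. Step 10. The hindered tertiary hydroxyl may fail to bind boron, so that hydride arrives undirected and with poor facial selectivity. Fallback, setting out from 18: Luche reduction (NaBH4, CeCl3·7H2O, MeOH, −78 °C) would give the allylic alcohols by external attack. The part that is 19 goes on as planned. The C4 epimer, (3R,3aS,4R,8aS)-diol F6, would be converted by Mitsunobu esterification with 4-methoxybenzoic acid (PPh3, DIAD, THF), with inversion at C4, directly into 21, where the route ends.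

**Further compounds**
F1 | step 8 | (6S)-6-[(3R)-3-hydroxy-4-methylpentyl]-3,6-dimethylcyclohept-2-en-1-one | O=C1C=C(C)CC[C@@](C)(CC[C@@H](O)C(C)C)C1
F2 | step 8 | (6S)-3,6-dimethyl-6-(4-methyl-3-oxopentyl)cyclohept-2-en-1-one | O=C1C=C(C)CC[C@@](C)(CCC(=O)C(C)C)C1
F3 | step 6 | (R)-triethyl[(1-iodo-4-methylpentan-3-yl)oxy]silane | ICC[C@@H](O[Si](CC)(CC)CC)C(C)C
F4 | step 6 | [(3R)-4-methyl-3-(triethylsilyloxy)pentyl]magnesium iodide | I[Mg]CC[C@@H](O[Si](CC)(CC)CC)C(C)C
F5 | step 6 | (6R)-3,6-dimethyl-6-[(3R)-4-methyl-3-(triethylsilyloxy)pentyl]cyclohept-2-en-1-one | O=C1C=C(C)CC[C@](C)(CC[C@@H](O[Si](CC)(CC)CC)C(C)C)C1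
F6 | step 10 | (3R,3aS,4R,8aS)-3-isopropyl-6,8a-dimethyl-1,2,3,3a,4,7,8,8a-octahydroazulene-3,4-diol | O[C@@H]1C=C(C)CC[C@@]2(C)CC[C@@](O)(C(C)C)[C@H]12
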